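Per litre of starting volume, both new flasks hold 0.30 M of D; G comes through the feed, 2.50 equiv in north-east and 5.00 equiv in west.

| flask | D | G | remark | time |
|---|---|---|---|---|
| eta | 0.30 M | 2.8 equiv (fed, over 100 s) | run made earlier; the fed solution adds 0.20 times the starting volume |  |
| zeta | 0.30 M | 7.5 equiv (fed, over 100 s) | run made earlier; the fed solution adds 0.20 times the starting volume |  |
| north-east | 0.30 M | 2.50 equiv (fed, over 100 s) | the fed solution adds 0.20 times the starting volume | 5.0 min |
| west | 0.30 M | 5.00 equiv (fed, over 100 s) | the fed solution adds 0.20 times the starting volume | 5.0 min |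

- eta (time / min: D / %, Q / %): 0.667: 96.6, 4.1; 1.33: 85.9, 9.4; 2.00: 74.1, 11.2; 2.50: 66.3, 10.6
- zeta (time / min: D / %, Q / %): 0.667: 88.9, 7.9; 1.33: 66.8, 11.3; 2.00: 43.5, 8.0; 2.50: 32.9, 5.1

(readings scatter by 0.5 percentage points)

- part of the D that has reacted at the end, north-east
- part of the D that has reacted at the end, west
- what raising the equivalents of G from its lowest to its highest value here does to the part of the D that has reacted (changes below 5 percentage points count as none) (it rises / no change / it falls)

1. **End state.** Q rises and then falls in both runs while D plus Q shrinks. I therefore count one G to make Q and a second to take Q further: two G per D lost. By that count both charges cover the D, so the question at 5.0 min is speed.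

2. **Speed.** Read between the last two readings, after the feed and with their scatter, D decays at 0.559 min⁻¹ in zeta and 0.222 min⁻¹ in eta. Their ratio, 2.52, is close to the ratio of charges, 2.68, so you may treat D as pseudo-first-order at a given G. Zeta's G over that interval, less two per D lost, is 1.57 M. This gives a reading of the D clock, the decay rate of D per molar of G: 0.357 L mol⁻¹ min⁻¹.

3. **First estimate.** Diluted and unreacted, G ends at 0.625 M in north-east and 1.25 M in west. The feed counts as half its length, so the logarithmic loss of D is 0.929 in north-east and 1.86 in west. That means 60.5% and 84.4% reacted.

4. **Objection.** G is being spent. At two per D lost, its mean after the feed drops by 0.194 M in north-east and 0.289 M in west. My figures become 50.3% and 78.0%.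

5. **Forecast.** It gives 53% and 79%, and on the trend, it rises: “More G clearly raises conversion.”

6. **Result.** The flasks give 51.2% and 78.6%; it rises, by 27 percentage points.

    D + G → L + Q (k = 0.00706 L mol⁻¹ s⁻¹)
    G + L ⇌ J, settled at all times (K = 6700 L mol⁻¹)
    G + Q → E (k = 0.0485 L mol⁻¹ s⁻¹)

In north-east, with the charges taken as if all present at once, Q has a half-life of 0.32 min by G + Q alone, shorter than the 2.2 min of D by D + G alone. At 5.00 min that flask holds 8.19% Q beside 43.0% E. It has lost 2.84 unbound G per D lost, more than my two. The D clock on its unbound G at 5.00 min gives 0.0932 min⁻¹.

Now leave west until 8.0 min: the D clock on the mean of its unbound G at the two times gives 0.222 min⁻¹, so the reckoning takes D from 21.4% to 11.0%. The computed flask holds 9.77% of D.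

All runs are calculated on assumed constants, and the scatter is random.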